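The route rests on opening the 2,2-dimethyl-2H-pyran ring fused to ring B at its two aryl bonds, O1–C8a and C4–C4a (chromene numbering), which sit on adjacent ring-B carbons. In one operation a 3-methoxybenzyne and 3-methylbut-2-enal combine: carbonyl [2+2] addition, 4π ring opening to an ortho-quinone methide and oxa-6π closure give the chromene, the aldehyde oxygen ending on the gem-dimethyl carbon. The precursor, 3-methoxy-2-(trimethylsilyl)phenyl triflate, has neither the pyran ring nor its oxygen. The methoxy oxygen that steers this step later relays the 1,1-dimethylallyl group (Claisen) and is exchanged for carbon through a quinone monoketal; ynone cyclisation and C3 hydroxylation finish the flavonol.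

Key step: step 1

Remark: the target has no stereocentre and no stereogenic double bond; the stereocentres met on the way (9, 13, 14, 20) are racemic and are destroyed before the end. Compounds 1, 2 and 17 are taken as commercial.

Step 1
Reactants: 1 3-methoxy-2-(trimethylsilyl)phenyl trifluoromethanesulfonate; 2 3-methylbut-2-enal
Product: 6 5-methoxy-2,2-dimethyl-2H-chromene, via 3-methoxybenzyne 3 (not isolated), via benzoxete 4 (not isolated), via ortho-quinone methide 5 (not isolated)
Conditions: CsF (3 equiv), 2 (5 equiv), MeCN, 25 → 50 °C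
Reagents that add atoms: none
Why: Fluoride-induced 1,2-elimination of 1 gives 3-methoxybenzyne 3; the carbonyl oxygen of 2 adds to the aryne carbon remote from the methoxy group and the aryl anion, held next to that inductively stabilising group, closes on the carbonyl carbon, so that a formal [2+2] addition (four-membered ring closure, polar and stepwise) sets the O1–C8a and C4–C4a bonds in benzoxete 4. Thermal 4π-electrocyclic opening of 4 gives ortho-quinone methide 5, whose (Z)-dienone closes the pyran ring by thermal disrotatory oxa-6π-electrocyclisation (O1–C2 bond) with return of aromaticity to the benzene ring. The closest known reaction type is the annulation of arynes with α,β-unsaturated aldehydes to 2H-chromenes. No stereocentre is formed. The step needs regioselectivity on the unsymmetrical aryne, which the methoxy-induced aryne distortion should secure by directing the oxygen nucleophile to the meta carbon, and chemoselectivity for C=O addition over ene reaction at the allylic methyl groups, which the excess of aldehyde supports.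

Step 2
Reactants: 6 5-methoxy-2,2-dimethyl-2H-chromene
Product: 7 2,2-dimethyl-2H-chromen-5-ol
Conditions: EtSNa (3 equiv), DMF, 130 °C; aq. HCl work-up
Reagents that add atoms: none
Why: Nucleophilic O-demethylation, in which the soft thiolate attacks the methyl group of the aryl methyl ether by SN2, should free the phenol under basic conditions that leave the chromene olefin untouched.

Step 3
Reactants: 7 2,2-dimethyl-2H-chromen-5-ol
Product: 8 2,2-dimethyl-5-[(3-methylbut-2-en-1-yl)oxy]-2H-chromene
Conditions: prenyl bromide (1.2 equiv), K2CO3, acetone, reflux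
Reagents that add atoms: 1-bromo-3-methylbut-2-ene (prenyl bromide), CC(C)=CCBr
Why: Williamson ether synthesis, the phenoxide being alkylated at oxygen by the primary allylic bromide.

Step 4
Reactants: 8 2,2-dimethyl-5-[(3-methylbut-2-en-1-yl)oxy]-2H-chromene
Product: 10 2,2-dimethyl-6-(2-methylbut-3-en-2-yl)-2H-chromen-5-ol, via ortho-dienone 9 (not isolated)
Conditions: PhNEt2, 185 °C, sealed tube, argon
Reagents that add atoms: none
Why: Aromatic Claisen rearrangement, in which the [3,3] shift can end productively only at C6 because the other ortho position (C4a) is substituted, and allylic inversion turns the O-prenyl group into the C-bound 1,1-dimethylallyl group before dienone 9 tautomerises to the phenol.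

Step 5
Reactants: 10 2,2-dimethyl-6-(2-methylbut-3-en-2-yl)-2H-chromen-5-ol
Product: 12 8,8-dimethoxy-2,2-dimethyl-6-(2-methylbut-3-en-2-yl)-2H-chromen-5(8H)-one, via 8-methoxyphenol 11 (not isolated)
Conditions: PhI(OAc)2 (2.2 equiv), MeOH, 0 → 25 °C
Reagents that add atoms: methanol, CO
Why: Oxidative dearomatisation of a para-unsubstituted phenol by a hypervalent iodine reagent in methanol, two successive two-electron oxidations with methanol capture at the free para carbon C8 giving the para-quinone monoketal, which places an oxygen on C8 and turns C5 into a ketone.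

Step 6
Reactants: 12 8,8-dimethoxy-2,2-dimethyl-6-(2-methylbut-3-en-2-yl)-2H-chromen-5(8H)-one
Product: 15 5-ethynyl-2,2-dimethyl-6-(2-methylbut-3-en-2-yl)-2H-chromen-8-ol, via quinol ketal 13 (not isolated), via para-quinol 14 (not isolated)
Conditions: HC≡CMgBr (3 equiv), THF, 0 → 25 °C; then AcOH/H2O (4:1), 25 °C; then Zn dust, 25 °C
Reagents that add atoms: ethynylmagnesium bromide, C#C[Mg]Br; water, O
Why: Grignard 1,2-addition of the small acetylide to the only carbonyl group, acid hydrolysis of the doubly allylic ketal and zinc reduction of the resulting para-quinol (reductive aromatisation with loss of the tertiary hydroxyl) should give the 5-alkynyl-8-phenol, the racemic carbinol centre of 13 and 14 disappearing on aromatisation.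

Step 7
Reactants: 15 5-ethynyl-2,2-dimethyl-6-(2-methylbut-3-en-2-yl)-2H-chromen-8-ol
Product: 16 5-ethynyl-8-(methoxymethoxy)-2,2-dimethyl-6-(2-methylbut-3-en-2-yl)-2H-chromene
Conditions: MOMCl, i-Pr2NEt, CH2Cl2, 0 → 25 °C
Reagents that add atoms: chloromethyl methyl ether (MOMCl), COCCl
Why: O-Alkylation of the phenol to its methoxymethyl ether, which masks the acidic hydroxyl for the organolithium steps that follow.

Step 8
Reactants: 17 2,4,6-trihydroxybenzaldehyde
Product: 18 2,4,6-trihydroxy-3-(3-methylbut-2-en-1-yl)benzaldehyde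
Conditions: prenyl bromide (1.0 equiv), DBU (1.1 equiv), THF, 0 → 25 °C
Reagents that add atoms: 1-bromo-3-methylbut-2-ene (prenyl bromide), CC(C)=CCBr
Why: Base-mediated C-alkylation of the phloroglucinol-type phenoxide (C-prenylation), the two free ring positions being equivalent so that only one mono-C-prenyl isomer can form.

Step 9
Reactants: 18 2,4,6-trihydroxy-3-(3-methylbut-2-en-1-yl)benzaldehyde
Product: 19 2-hydroxy-4,6-bis(methoxymethoxy)-3-(3-methylbut-2-en-1-yl)benzaldehyde
Conditions: MOMCl (2.1 equiv), i-Pr2NEt, CH2Cl2, 0 °C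
Reagents that add atoms: chloromethyl methyl ether (MOMCl), COCCl
Why: Selective methoxymethyl ether formation, in which the 4-hydroxyl and the less hindered 6-hydroxyl should react while the 2-hydroxyl, flanked by the prenyl group and hydrogen-bonded to the formyl group, should stay free.

Step 10
Reactants: 16 5-ethynyl-8-(methoxymethoxy)-2,2-dimethyl-6-(2-methylbut-3-en-2-yl)-2H-chromene; 19 2-hydroxy-4,6-bis(methoxymethoxy)-3-(3-methylbut-2-en-1-yl)benzaldehyde
Product: 20 1-[2-hydroxy-4,6-bis(methoxymethoxy)-3-(3-methylbut-2-en-1-yl)phenyl]-3-[8-(methoxymethoxy)-2,2-dimethyl-6-(2-methylbut-3-en-2-yl)-2H-chromen-5-yl]prop-2-yn-1-ol (racemic)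
Conditions: 16, n-BuLi, THF, −78 °C; then 19 pretreated with NaH (1.0 equiv, THF, 0 °C); −78 → 0 °C; AcOH quench
Reagents that add atoms: none
Why: Addition of a lithium acetylide to an aldehyde (alkynylation) with the phenol of 19 masked as its sodium phenoxide, the new carbinol stereocentre forming as a racemate that is removed in step 11.

Step 11
Reactants: 20 the propargylic alcohol of step 10
Product: 22 5,7-bis(methoxymethoxy)-2-[8-(methoxymethoxy)-2,2-dimethyl-6-(2-methylbut-3-en-2-yl)-2H-chromen-5-yl]-8-(3-methylbut-2-en-1-yl)-4H-chromen-4-one, via ynone 21 (not isolated)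
Conditions: activated MnO2 (20 equiv), CH2Cl2, 25 °C; filter; then K2CO3, dry acetone, reflux
Reagents that add atoms: none
Why: MnO2 oxidation of the benzylic propargylic alcohol gives the ortho-hydroxyaryl ynone, whose phenoxide should close ring C by 6-endo-dig oxa-Michael addition at the alkyne carbon β to the carbonyl, attack at an sp carbon tolerating the two ortho substituents of ring B and an aprotic medium being expected to favour the carbonyl-stabilised allenolate path over 5-exo closure.

Step 12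
Reactants: 22 the flavone of step 11
Product: 24 3-hydroxy-5,7-bis(methoxymethoxy)-2-[8-(methoxymethoxy)-2,2-dimethyl-6-(2-methylbut-3-en-2-yl)-2H-chromen-5-yl]-8-(3-methylbut-2-en-1-yl)-4H-chromen-4-one, via 3-boronate 23 (not isolated)
Conditions: LiN(i-Pr)2 (1.5 equiv), THF, −78 °C; B(OMe)3, −78 → 0 °C; then 30% H2O2, pH 7 phosphate buffer, 0 → 25 °C
Reagents that add atoms: hydrogen peroxide, OO
Why: Carbonyl-assisted C3 lithiation of the flavone, borylation and oxidative cleavage of the C–B bond (boronate oxidation) should install the 3-hydroxyl, the nucleophilic peroxide sparing the three olefins.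

Step 13
Reactants: 24 the tris(methoxymethyl) flavonol of step 12
Product: 25 3,5,7-trihydroxy-2-[8-hydroxy-2,2-dimethyl-6-(2-methylbut-3-en-2-yl)-2H-chromen-5-yl]-8-(3-methylbut-2-en-1-yl)-4H-chromen-4-one (CNP0241222.0)
Conditions: 3 M aq. HCl/MeOH (1:10), 45 °C
Reagents that add atoms: none
Why: Acid-catalysed acetal exchange with methanol (methoxymethyl ether cleavage) should free the 5-, 7- and 4′-hydroxyls under conditions commonly tolerated by prenyl and chromene groups.

Compound list

1 | 3-methoxy-2-(trimethylsilyl)phenyl trifluoromethanesulfonate | COc1cccc(OS(=O)(=O)C(F)(F)F)c1[Si](C)(C)C | starting material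
2 | 3-methylbut-2-enal | CC(C)=CC=O | starting material
3 | 3-methoxybenzyne (not isolated) | COC1=CC=CC#C1 | intermediate
4 | 3-methoxy-2-(2-methylprop-1-en-1-yl)-2H-benzo[b]oxete (not isolated) | COc1cccc2OC(C=C(C)C)c12 | intermediate
5 | (6Z)-5-methoxy-6-(3-methylbut-2-en-1-ylidene)cyclohexa-2,4-dien-1-one (not isolated) | O=C1C=CC=C(OC)/C1=C/C=C(C)C | intermediate
6 | 5-methoxy-2,2-dimethyl-2H-chromene | COc1cccc2OC(C)(C)C=Cc12 | intermediate
7 | 2,2-dimethyl-2H-chromen-5-ol | Oc1cccc2OC(C)(C)C=Cc12 | intermediate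
8 | 2,2-dimethyl-5-[(3-methylbut-2-en-1-yl)oxy]-2H-chromene | CC(C)=CCOc1cccc2OC(C)(C)C=Cc12 | intermediate
9 | 2,2-dimethyl-6-(2-methylbut-3-en-2-yl)-2H-chromen-5(6H)-one (racemic, not isolated) | C=CC(C)(C)C1C=CC2=C(C=CC(C)(C)O2)C1=O | intermediate
10 | 2,2-dimethyl-6-(2-methylbut-3-en-2-yl)-2H-chromen-5-ol | C=CC(C)(C)c1ccc2OC(C)(C)C=Cc2c1O | intermediate
11 | 8-methoxy-2,2-dimethyl-6-(2-methylbut-3-en-2-yl)-2H-chromen-5-ol (not isolated) | C=CC(C)(C)c1cc(OC)c2OC(C)(C)C=Cc2c1O | intermediate
12 | 8,8-dimethoxy-2,2-dimethyl-6-(2-methylbut-3-en-2-yl)-2H-chromen-5(8H)-one | C=CC(C)(C)C1=CC(OC)(OC)C2=C(C=CC(C)(C)O2)C1=O | intermediate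
13 | 5-ethynyl-8,8-dimethoxy-2,2-dimethyl-6-(2-methylbut-3-en-2-yl)-5,8-dihydro-2H-chromen-5-ol (racemic, not isolated) | C#CC1(O)C(C(C)(C)C=C)=CC(OC)(OC)C2=C1C=CC(C)(C)O2 | intermediate
14 | 5-ethynyl-5-hydroxy-2,2-dimethyl-6-(2-methylbut-3-en-2-yl)-2H-chromen-8(5H)-one (racemic, not isolated) | C#CC1(O)C(C(C)(C)C=C)=CC(=O)C2=C1C=CC(C)(C)O2 | intermediate
15 | 5-ethynyl-2,2-dimethyl-6-(2-methylbut-3-en-2-yl)-2H-chromen-8-ol | C#Cc1c(C(C)(C)C=C)cc(O)c2OC(C)(C)C=Cc12 | intermediate
16 | 5-ethynyl-8-(methoxymethoxy)-2,2-dimethyl-6-(2-methylbut-3-en-2-yl)-2H-chromene | C#Cc1c(C(C)(C)C=C)cc(OCOC)c2OC(C)(C)C=Cc12 | intermediate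
17 | 2,4,6-trihydroxybenzaldehyde | O=Cc1c(O)cc(O)cc1O | starting material
18 | 2,4,6-trihydroxy-3-(3-methylbut-2-en-1-yl)benzaldehyde | CC(C)=CCc1c(O)cc(O)c(C=O)c1O | intermediate
19 | 2-hydroxy-4,6-bis(methoxymethoxy)-3-(3-methylbut-2-en-1-yl)benzaldehyde | CC(C)=CCc1c(OCOC)cc(OCOC)c(C=O)c1O | intermediate
20 | 1-[2-hydroxy-4,6-bis(methoxymethoxy)-3-(3-methylbut-2-en-1-yl)phenyl]-3-[8-(methoxymethoxy)-2,2-dimethyl-6-(2-methylbut-3-en-2-yl)-2H-chromen-5-yl]prop-2-yn-1-ol (racemic) | CC(C)=CCc1c(OCOC)cc(OCOC)c(C(O)C#Cc2c(C(C)(C)C=C)cc(OCOC)c3OC(C)(C)C=Cc23)c1O | intermediate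
21 | 1-[2-hydroxy-4,6-bis(methoxymethoxy)-3-(3-methylbut-2-en-1-yl)phenyl]-3-[8-(methoxymethoxy)-2,2-dimethyl-6-(2-methylbut-3-en-2-yl)-2H-chromen-5-yl]prop-2-yn-1-one (not isolated) | CC(C)=CCc1c(OCOC)cc(OCOC)c(C(=O)C#Cc2c(C(C)(C)C=C)cc(OCOC)c3OC(C)(C)C=Cc23)c1O | intermediate
22 | 5,7-bis(methoxymethoxy)-2-[8-(methoxymethoxy)-2,2-dimethyl-6-(2-methylbut-3-en-2-yl)-2H-chromen-5-yl]-8-(3-methylbut-2-en-1-yl)-4H-chromen-4-one | CC(C)=CCc1c(OCOC)cc(OCOC)c2c(=O)cc(-c3c(C(C)(C)C=C)cc(OCOC)c4OC(C)(C)C=Cc34)oc12 | intermediate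
23 | dimethyl {5,7-bis(methoxymethoxy)-2-[8-(methoxymethoxy)-2,2-dimethyl-6-(2-methylbut-3-en-2-yl)-2H-chromen-5-yl]-8-(3-methylbut-2-en-1-yl)-4-oxo-4H-chromen-3-yl}boronate (not isolated) | CC(C)=CCc1c(OCOC)cc(OCOC)c2c(=O)c(B(OC)OC)c(-c3c(C(C)(C)C=C)cc(OCOC)c4OC(C)(C)C=Cc34)oc12 | intermediate
24 | 3-hydroxy-5,7-bis(methoxymethoxy)-2-[8-(methoxymethoxy)-2,2-dimethyl-6-(2-methylbut-3-en-2-yl)-2H-chromen-5-yl]-8-(3-methylbut-2-en-1-yl)-4H-chromen-4-one | CC(C)=CCc1c(OCOC)cc(OCOC)c2c(=O)c(O)c(-c3c(C(C)(C)C=C)cc(OCOC)c4OC(C)(C)C=Cc34)oc12 | intermediate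
25 | 3,5,7-trihydroxy-2-[8-hydroxy-2,2-dimethyl-6-(2-methylbut-3-en-2-yl)-2H-chromen-5-yl]-8-(3-methylbut-2-en-1-yl)-4H-chromen-4-one (CNP0241222.0) | C=CC(C)(C)c1cc(O)c2c(c1-c1oc3c(CC=C(C)C)c(O)cc(O)c3c(=O)c1O)C=CC(C)(C)O2 | target

Total step count: 13. Longest linear sequence: 11 steps (steps 1–7, then 10–13); steps 8 and 9 form the ring-A branch.

Steps most likely to fail

1. Step 6. The 1,2-addition may be slow at a carbonyl flanked by the carbon that bears the tert-alkyl group. In the acid stage, reduction may also outrun ketal hydrolysis, which would leave a methyl ether on C8, or the tertiary propargylic carbinol may ionise and rearrange. The fallback sets out from 12 and comes back at 16 by known chemistry. The ketal of 12 is hydrolysed with aqueous oxalic acid in THF to the para-quinone 2,2-dimethyl-6-(2-methylbut-3-en-2-yl)-2H-chromene-5,8-dione F1, which is reduced with Na2S2O4 (EtOAc/H2O) to 2,2-dimethyl-6-(2-methylbut-3-en-2-yl)-2H-chromene-5,8-diol F2. The unhindered 8-hydroxyl is protected selectively (MOMCl, 1.0 equiv, i-Pr2NEt) to give 8-(methoxymethoxy)-2,2-dimethyl-6-(2-methylbut-3-en-2-yl)-2H-chromen-5-ol F3. The hindered 5-hydroxyl is converted with Tf2O and pyridine into 8-(methoxymethoxy)-2,2-dimethyl-6-(2-methylbut-3-en-2-yl)-2H-chromen-5-yl trifluoromethanesulfonate F4. Sonogashira coupling with ethynyltrimethylsilane (PdCl2(PPh3)2, CuI, Et3N, DMF, 80 °C) gives {[8-(methoxymethoxy)-2,2-dimethyl-6-(2-methylbut-3-en-2-yl)-2H-chromen-5-yl]ethynyl}trimethylsilane F5, and K2CO3 in MeOH removes the silyl group to reach 16.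

2. Step 11. The phenoxide may close on the other alkyne carbon (5-exo-dig) and give a benzofuranone instead of the pyranone. The fallback sets out from 20 and comes back at 22. Ynone 21 is isolated after the MnO2 oxidation and treated with diethylamine (EtOH, 25 °C) to give the conjugate adduct 3-(diethylamino)-1-[2-hydroxy-4,6-bis(methoxymethoxy)-3-(3-methylbut-2-en-1-yl)phenyl]-3-[8-(methoxymethoxy)-2,2-dimethyl-6-(2-methylbut-3-en-2-yl)-2H-chromen-5-yl]prop-2-en-1-one F6 (olefin geometry not controlled). Heating F6 in EtOH closes the ring by addition–elimination at the amine-bearing carbon with loss of diethylamine, a path that can give only the six-membered ring.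

3. Step 4. At the rearrangement temperature the freed phenol may react further, by abnormal Claisen isomerisation of the side chain or by addition of its O–H across the new vinyl group. The fallback sets out from 8 and comes back at 10. The rearrangement is run in PhNEt2 with acetic anhydride and NaOAc, so that the phenol is acylated as it forms and is obtained as 2,2-dimethyl-6-(2-methylbut-3-en-2-yl)-2H-chromen-5-yl acetate F7. Methanolysis (K2CO3, MeOH, 25 °C) then gives 10.

Further compounds

F1 | step 6 | 2,2-dimethyl-6-(2-methylbut-3-en-2-yl)-2H-chromene-5,8-dione | C=CC(C)(C)C1=CC(=O)C2=C(C=CC(C)(C)O2)C1=O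
F2 | step 6 | 2,2-dimethyl-6-(2-methylbut-3-en-2-yl)-2H-chromene-5,8-diol | C=CC(C)(C)c1cc(O)c2OC(C)(C)C=Cc2c1O
F3 | step 6 | 8-(methoxymethoxy)-2,2-dimethyl-6-(2-methylbut-3-en-2-yl)-2H-chromen-5-ol | C=CC(C)(C)c1cc(OCOC)c2OC(C)(C)C=Cc2c1O
F4 | step 6 | 8-(methoxymethoxy)-2,2-dimethyl-6-(2-methylbut-3-en-2-yl)-2H-chromen-5-yl trifluoromethanesulfonate | C=CC(C)(C)c1cc(OCOC)c2OC(C)(C)C=Cc2c1OS(=O)(=O)C(F)(F)F
F5 | step 6 | {[8-(methoxymethoxy)-2,2-dimethyl-6-(2-methylbut-3-en-2-yl)-2H-chromen-5-yl]ethynyl}trimethylsilane | C=CC(C)(C)c1cc(OCOC)c2OC(C)(C)C=Cc2c1C#C[Si](C)(C)C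
F6 | step 11 | 3-(diethylamino)-1-[2-hydroxy-4,6-bis(methoxymethoxy)-3-(3-methylbut-2-en-1-yl)phenyl]-3-[8-(methoxymethoxy)-2,2-dimethyl-6-(2-methylbut-3-en-2-yl)-2H-chromen-5-yl]prop-2-en-1-one | CCN(CC)C(=CC(=O)c1c(O)c(CC=C(C)C)c(OCOC)cc1OCOC)c1c(C(C)(C)C=C)cc(OCOC)c2OC(C)(C)C=Cc12
F7 | step 4 | 2,2-dimethyl-6-(2-methylbut-3-en-2-yl)-2H-chromen-5-yl acetate | C=CC(C)(C)c1ccc2OC(C)(C)C=Cc2c1OC(C)=O
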